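**Retrosynthetic overview**
1. No C–C bond is made and no ring is built: the 11-membered ring is bought intact as α-humulene (1) and the arene as p-coumaric acid, so both key disconnections are C–O bonds.
2. Carbinol C–O bond: the trans-disubstituted alkene of 1 is hydrated regio-, chemo- and enantioselectively (CuH hydroboration to boronate 2, then stereoretentive oxidation) to the (R)-alcohol 3.
3. Z-enoate: (E)-p-coumaric acid (4) is photoisomerised to (Z)-p-coumaric acid (5).
4. Ester alkyl C–O bond (last step): 3 + 5 give target 6 by Mitsunobu esterification with inversion (1R to 1S), without protecting groups.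

Locants: in humulene, C4=C5 is the trans-disubstituted alkene and C6 the quaternary carbon; in the alcohol and ester names the carbinol carbon (former humulene C4) is C1, and the target is the 1S ester.

Assumption: (S)-DTBM-SEGPHOS is taken to give the 1R boronate and alcohol; the sense of induction is checked on the first run (Mosher ester analysis) and, if opposite, the commercial (R)-ligand is used instead.

**Step 1**
Reactants: 1 α-humulene, (1E,4E,8E)-2,6,6,9-tetramethylcycloundeca-1,4,8-triene
Product: 3 (1R,3E,7E)-3,7,10,10-tetramethylcycloundeca-3,7-dien-1-ol, via (R)-pinacol boronate 2 (not isolated)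
Conditions: CuCl (5 mol%), (S)-DTBM-SEGPHOS (5.5 mol%), KOtBu (10 mol%), HBpin (1.5 equiv), cyclohexane, 40 °C, 36 h; then THF, 3 M NaOH, 30% H2O2, 0 °C to rt
Reagents that add atoms: pinacolborane, CC1(C)OBOC1(C)C (Bpin group of 2); hydrogen peroxide, OO (hydroxyl oxygen of 3)
Why: Proposed new method: a monovalent copper hydride L*CuH (from CuCl, KOtBu and HBpin) should undergo syn-hydrocupration only at the strained trans-disubstituted C4=C5 bond, because unactivated trisubstituted alkenes do not insert into ligated CuH, with the bulky (DTBM-SEGPHOS)Cu going to C4 and hydride to C5 to avoid the quaternary C6 and with the ligand choosing one enantiotopic face of the rapidly flipping ring, after which stereoretentive σ-bond metathesis with HBpin gives 2 and stereoretentive boron-to-oxygen 1,2-migration in the peroxide oxidation forms the C–O bond and fixes C1 of 3 as R (asymmetric hydroboration–oxidation); the closest known reaction types are CuH-catalysed asymmetric hydroboration of internal alkenes that carry a polar directing group and CuH-catalysed hydroamination of simple trans-dialkyl alkenes, neither shown on a directing-group-free, sterically biased macrocyclic triene.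

**Step 2**
Reactants: 4 (E)-p-coumaric acid, (2E)-3-(4-hydroxyphenyl)prop-2-enoic acid
Product: 5 (Z)-p-coumaric acid, (2Z)-3-(4-hydroxyphenyl)prop-2-enoic acid
Conditions: hν (365 nm LED), MeOH (0.02 M), N2, rt; C18 chromatography (H2O/MeCN, 0.1% HCO2H) in the dark, recovered 4 recycled
Reagents that add atoms: none
Why: Direct E-to-Z photoisomerisation of the cinnamate chromophore gives a Z-enriched photostationary mixture because the E acid absorbs more strongly at this wavelength, dilute solution suppresses [2+2] dimerisation, and no stereocentre is involved.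

**Step 3**
Reactants: 3 (1R,3E,7E)-3,7,10,10-tetramethylcycloundeca-3,7-dien-1-ol; 5 (Z)-p-coumaric acid
Product: 6 (1S,3E,7E)-3,7,10,10-tetramethylcycloundeca-3,7-dien-1-yl (2Z)-3-(4-hydroxyphenyl)prop-2-enoate
Conditions: 5 (1.5 equiv), PPh3 (1.5 equiv), DIAD (1.5 equiv), THF, 0 °C to rt, amber glassware
Reagents that add atoms: none
Why: Mitsunobu reaction, in which the PPh3/DIAD betaine deprotonates the carboxylic acid (pKa about 4.5) in preference to the phenol (pKa about 10) and the carboxylate displaces the alkoxyphosphonium of 3 by SN2 with inversion, so the alkyl C–O bond is formed and 1R becomes 1S while the Z-enoate and both ring E-alkenes are untouched.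

**Compound list**
1 | α-humulene, (1E,4E,8E)-2,6,6,9-tetramethylcycloundeca-1,4,8-triene | C/C1=C\CC(C)(C)/C=C/C/C(C)=C/CC1 | starting material
2 | 2-[(1R,3E,7E)-3,7,10,10-tetramethylcycloundeca-3,7-dien-1-yl]-4,4,5,5-tetramethyl-1,3,2-dioxaborolane ((R)-pinacol boronate) | C/C1=C\CC(C)(C)C[C@@H](B2OC(C)(C)C(C)(C)O2)C/C(C)=C/CC1 | intermediate
3 | (1R,3E,7E)-3,7,10,10-tetramethylcycloundeca-3,7-dien-1-ol | C/C1=C\CC(C)(C)C[C@@H](O)C/C(C)=C/CC1 | intermediate
4 | (E)-p-coumaric acid, (2E)-3-(4-hydroxyphenyl)prop-2-enoic acid | OC(=O)/C=C/c1ccc(O)cc1 | starting material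
5 | (Z)-p-coumaric acid, (2Z)-3-(4-hydroxyphenyl)prop-2-enoic acid | OC(=O)/C=C\c1ccc(O)cc1 | intermediate
6 | (1S,3E,7E)-3,7,10,10-tetramethylcycloundeca-3,7-dien-1-yl (2Z)-3-(4-hydroxyphenyl)prop-2-enoate | C/C1=C\CC(C)(C)C[C@H](OC(=O)/C=C\c2ccc(O)cc2)C/C(C)=C/CC1 | target

**Step count and risks**
Total step count: 3. Longest linear sequence: 2 steps (1 to 3 to 6; the branch 4 to 5 to 6 is also 2 steps).

Most likely to fail, in order of risk:

Step 1 (proposed new method). Insertion next to the quaternary carbon may be slow, and regio- or face-selectivity may be incomplete. The fallback uses known chemistry, sets out from 1 and comes back at 3. Disiamylborane (THF, 0 °C to rt) is a dialkylborane that adds to 1,2-disubstituted alkenes with boron at the less hindered carbon and leaves trisubstituted alkenes alone. It gives the alkyl-disiamylborane F1. NaOH/H2O2 oxidation gives the racemic alcohol F2. Preparative chiral SFC on an amylose-type phase then delivers 3; the other enantiomer can feed the retention route given for step 3.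

Step 3 (Mitsunobu). Elimination or transannular participation in the medium ring, or erosion of the Z geometry, could lower the yield. The fallback replaces inversion by acylation with retention, sets out from 1 and 5 and comes back at 6. Step 1 is run with (R)-DTBM-SEGPHOS to give the (S)-pinacol boronate F3 and, after oxidation, the (1S)-alcohol F4. Acid 5 is bis-silylated (TBSCl, imidazole, DMF) to the silyl ester silyl ether F5. Its silyl ester is cleaved (K2CO3, MeOH/THF/H2O) to the phenol-silylated Z acid F6. Carbodiimide esterification of F4 with F6 (EDC·HCl, 5 mol% DMAP, CH2Cl2, 0 °C) leaves the carbinol C–O bond intact and gives the silyl-protected ester F7. TBAF/AcOH in THF at 0 °C gives 6.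

Step 2 (photoisomerisation of the free acid). The photostationary ratio may be modest, and the polar Z and E acids may be hard to separate. The fallback moves the isomerisation to the last stage, sets out from 3 and 4 and comes back at 6. Mitsunobu esterification of 3 with the cheap E acid 4 (PPh3, DIAD, THF) gives the E-coumarate ester F8. Triplet-sensitised E-to-Z isomerisation of the cinnamate (fac-Ir(ppy)3 1 mol%, 450 nm LED, MeCN) cannot excite the isolated ring alkenes. It gives a Z-enriched mixture from which 6 is separated on silica, and F8 is recycled.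

**Further compounds**
F1 | step 1 | bis(3-methylbutan-2-yl)[(3E,7E)-3,7,10,10-tetramethylcycloundeca-3,7-dien-1-yl]borane (racemic at C1) | C/C1=C\CC(C)(C)CC(B(C(C)C(C)C)C(C)C(C)C)C/C(C)=C/CC1
F2 | step 1 | racemic (3E,7E)-3,7,10,10-tetramethylcycloundeca-3,7-dien-1-ol | C/C1=C\CC(C)(C)CC(O)C/C(C)=C/CC1
F3 | step 3 | 2-[(1S,3E,7E)-3,7,10,10-tetramethylcycloundeca-3,7-dien-1-yl]-4,4,5,5-tetramethyl-1,3,2-dioxaborolane | C/C1=C\CC(C)(C)C[C@H](B2OC(C)(C)C(C)(C)O2)C/C(C)=C/CC1
F4 | step 3 | (1S,3E,7E)-3,7,10,10-tetramethylcycloundeca-3,7-dien-1-ol | C/C1=C\CC(C)(C)C[C@H](O)C/C(C)=C/CC1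
F5 | step 3 | tert-butyldimethylsilyl (2Z)-3-[4-(tert-butyldimethylsilyloxy)phenyl]prop-2-enoate | CC(C)(C)[Si](C)(C)OC(=O)/C=C\c1ccc(O[Si](C)(C)C(C)(C)C)cc1
F6 | step 3 | (2Z)-3-[4-(tert-butyldimethylsilyloxy)phenyl]prop-2-enoic acid | OC(=O)/C=C\c1ccc(O[Si](C)(C)C(C)(C)C)cc1
F7 | step 3 | (1S,3E,7E)-3,7,10,10-tetramethylcycloundeca-3,7-dien-1-yl (2Z)-3-[4-(tert-butyldimethylsilyloxy)phenyl]prop-2-enoate | C/C1=C\CC(C)(C)C[C@H](OC(=O)/C=C\c2ccc(O[Si](C)(C)C(C)(C)C)cc2)C/C(C)=C/CC1
F8 | step 2 | (1S,3E,7E)-3,7,10,10-tetramethylcycloundeca-3,7-dien-1-yl (2E)-3-(4-hydroxyphenyl)prop-2-enoate | C/C1=C\CC(C)(C)C[C@H](OC(=O)/C=C/c2ccc(O)cc2)C/C(C)=C/CC1
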